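The route rests on cutting both diaryl ketone bonds between C1 of each inner ring A and its carbonyl carbon. Each outer ring B carries a methyl group at C6 next to the acylated C1, so every ortho-methyl aryl ketone is read as a ring-opened benzocyclobutenol. In one operation the methylene-bridged core is lithiated on both rings at C1, the carbon between the C2 and C6 oxygens; each anion adds to the strained carbonyl of a benzyloxy methoxy benzocyclobutenone, and both four-membered rings open to the C6-methyl ketones. The precursor is the symmetric tetra-MOM ether of bis(2,4-dihydroxy-6-methoxyphenyl)methane, which keeps its C4 methoxy groups and has C1 and C5 unsubstituted.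

Key step: step 7

Remark: ring A is numbered C1 (ketone-bearing carbon), C2 (OH), C3 (bridging CH2), C4 (OMe), C5 (H), C6 (OH). Ring B is numbered C1 (ketone-bearing carbon), C2 (OMe), C4 (OH), C6 (CH3). The benzocyclobutenone keeps its bicyclo[4.2.0] numbering (C7 carbonyl, C8 CH2). Assumption: methyl 2,4,6-trihydroxybenzoate and 4-bromo-3-methoxyphenol are purchased; this bromophenol is chosen because its bromide has a single ortho hydrogen, so only one aryne can form.

Step 1
Reactants: 1 methyl 2,4,6-trihydroxybenzoate
Product: 2 methyl 2,6-dihydroxy-4-methoxybenzoate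
Conditions: Me2SO4 (1.0 equiv), K2CO3 (1.0 equiv), acetone, 0 °C to rt
Reagents that add atoms: dimethyl sulfate, COS(=O)(=O)OC
Why: Williamson O-methylation should be confined to the 4-hydroxyl, which is para to the ester, the most acidic and the only phenol not hydrogen-bonded to the ester group, so one equivalent of base and of dimethyl sulfate leaves the two flanking hydroxyls free.

Step 2
Reactants: 2 methyl 2,6-dihydroxy-4-methoxybenzoate (two molecules per bridge, used in excess); 3 formaldehyde
Product: 5 dimethyl 3,3'-methylenebis(2,6-dihydroxy-4-methoxybenzoate), via hydroxymethyl phenol 4 (not isolated)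
Conditions: 37% aq. CH2O (0.4 equiv relative to 2), 2% aq. KOH, 0 °C to rt, Ar; then 1 M HCl
Reagents that add atoms: none
Why: Base-mediated phenol–formaldehyde condensation (Lederer–Manasse hydroxymethylation, then alkylation of a second phenoxide by the dehydrated hydroxymethyl phenol) should bridge two molecules at C3 of the benzoate, the only kind of free ring carbon because the ester blocks the site between the hydroxyls, while the deficit of formaldehyde holds the reaction at the dimer.

Step 3
Reactants: 5 dimethyl 3,3'-methylenebis(2,6-dihydroxy-4-methoxybenzoate)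
Product: 7 bis(2,4-dihydroxy-6-methoxyphenyl)methane, via diacid 6 (not isolated)
Conditions: 3 M aq. NaOH, 95 °C, Ar; then AcOH to pH 5, 80 °C
Reagents that add atoms: none
Why: Ester saponification followed by protodecarboxylation should clear both blocking groups, because a 2,6-dihydroxybenzoic acid on so electron-rich a ring is protonated at the ipso carbon and loses CO2 on gentle warming in weak acid.

Step 4
Reactants: 7 bis(2,4-dihydroxy-6-methoxyphenyl)methane
Product: 8 bis[6-methoxy-2,4-bis(methoxymethoxy)phenyl]methane
Conditions: MOMCl (6 equiv), i-Pr2NEt (8 equiv), CH2Cl2, 0 °C to rt, Ar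
Reagents that add atoms: chloromethyl methyl ether, COCCl
Why: Phenol O-alkylation with the reactive alpha-chloro ether under amine base should cap all four hydroxyls as MOM acetals, which survive n-BuLi and supply the chelating oxygens for the later metalation.

Step 5
Reactants: 9 4-bromo-3-methoxyphenol
Product: 10 4-(benzyloxy)-1-bromo-2-methoxybenzene
Conditions: BnBr (1.1 equiv), K2CO3 (1.5 equiv), DMF, rt
Reagents that add atoms: benzyl bromide, BrCc1ccccc1
Why: Williamson etherification of the single phenol should be clean, and the benzyl ether tolerates the amide base, the aqueous acid and the aryllithium that follow.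

Step 6
Reactants: 10 4-(benzyloxy)-1-bromo-2-methoxybenzene; 11 1,1-dimethoxyethene
Product: 14 3-(benzyloxy)-5-methoxybicyclo[4.2.0]octa-1,3,5-trien-7-one, via aryne 12 (not isolated), via dimethyl acetal 13 (not isolated)
Conditions: NaNH2 (3 equiv), 11 (3 equiv), THF, 65 °C; then 1 M aq. HCl, THF, rt
Reagents that add atoms: water, O
Why: Aryne [2+2] cycloaddition should work here because dehydrobromination can only take the one hydrogen ortho to bromine, the ketene acetal CH2 then attacks the aryne carbon meta to the methoxy group so that the developing aryl anion sits next to that oxygen and closes onto the oxocarbenium carbon, and mild aqueous acid hydrolyses the acetal to the ketone beside the methoxy-bearing carbon.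

Step 7
Reactants: 8 bis[6-methoxy-2,4-bis(methoxymethoxy)phenyl]methane; 14 3-(benzyloxy)-5-methoxybicyclo[4.2.0]octa-1,3,5-trien-7-one (two molecules)
Product: 18 tetra-MOM dibenzyl digriseophene A, via dilithio arene 15 (not isolated), via bis-cyclobutenoxide 16 (not isolated), via bis-dienolate 17 (not isolated)
Conditions: n-BuLi (2.2 equiv), TMEDA (2.2 equiv), THF, 0 °C; then 14 (2.1 equiv), −78 °C to rt; sat. aq. NH4Cl
Reagents that add atoms: none
Why: Directed ortho-metalation should place lithium on each ring A at C1, the carbon flanked by the two chelating MOM ethers at C2 and C6, in preference to C5 (one MOM and one methoxy neighbour) and to the doubly benzylic bridging CH2, which is reached more slowly under kinetic, coordination-driven control. Each aryllithium then adds 1,2 to the carbonyl C7 of 14, which is pinned back in the four-membered ring and cannot enolise without creating a benzocyclobutadiene, to give the lithium benzocyclobutenoxide 16. On warming, the oxido substituent drives a conrotatory 4π electrocyclic opening of the C7–C8 bond with the oxygen turning outward, and protonation of the resulting ortho-quinodimethane enolate 17 at its exocyclic CH2 on quench restores the aromaticity of ring B and delivers the C6 methyl group next to the new ketone. The closest known reaction type is the addition of aryllithiums to benzocyclobutenones followed by oxy-anion-accelerated ring opening to ortho-tolyl ketones; no ring is closed and no stereocentre is created. The step needs site selectivity in the metalation, secured by the pair of MOM groups around C1 of ring A, and cleavage of the C7–C8 bond instead of the C6–C7 aryl bond, secured because only the former is a thermally allowed electrocyclic path ending in a conjugated enolate. The ketone is added cold and held close to two equivalents so that addition is complete before ring opening and the dienolate meets no spare electrophile.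

Step 8
Reactants: 18 tetra-MOM dibenzyl digriseophene A
Product: 20 digriseophene A, via tetra-MOM bisphenol 19 (not isolated)
Conditions: H2 (1 atm), 10% Pd/C, MeOH–THF, rt; filter; then conc. HCl (cat.), MeOH–THF, 45 °C
Reagents that add atoms: none
Why: Benzyl ether hydrogenolysis over Pd/C under neutral conditions should leave the hindered diaryl ketones untouched, and acid-catalysed acetal exchange with methanol then frees the four MOM-protected phenols while the acylated rings A resist acid cleavage of the methylene bridge.

Compound list
1 | methyl 2,4,6-trihydroxybenzoate | COC(=O)c1c(O)cc(O)cc1O | starting material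
2 | methyl 2,6-dihydroxy-4-methoxybenzoate | COC(=O)c1c(O)cc(OC)cc1O | intermediate
3 | formaldehyde | C=O | starting material
4 | methyl 2,6-dihydroxy-3-(hydroxymethyl)-4-methoxybenzoate (hydroxymethyl phenol) | COC(=O)c1c(O)cc(OC)c(CO)c1O | intermediate
5 | dimethyl 3,3'-methylenebis(2,6-dihydroxy-4-methoxybenzoate) | COC(=O)c1c(O)cc(OC)c(Cc2c(OC)cc(O)c(C(=O)OC)c2O)c1O | intermediate
6 | 3,3'-methylenebis(2,6-dihydroxy-4-methoxybenzoic acid) (diacid) | OC(=O)c1c(O)cc(OC)c(Cc2c(OC)cc(O)c(C(=O)O)c2O)c1O | intermediate
7 | bis(2,4-dihydroxy-6-methoxyphenyl)methane | COc1cc(O)cc(O)c1Cc1c(OC)cc(O)cc1O | intermediate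
8 | bis[6-methoxy-2,4-bis(methoxymethoxy)phenyl]methane | COc1cc(OCOC)cc(OCOC)c1Cc1c(OC)cc(OCOC)cc1OCOC | intermediate
9 | 4-bromo-3-methoxyphenol | COc1cc(O)ccc1Br | starting material
10 | 4-(benzyloxy)-1-bromo-2-methoxybenzene | COc1cc(OCc2ccccc2)ccc1Br | intermediate
11 | 1,1-dimethoxyethene | C=C(OC)OC | starting material
12 | 5-(benzyloxy)-3-methoxybenzyne (1,2-didehydroarene; triple bond between the carbon ortho to OMe and its hydrogen-free neighbour) | COC1=CC(OCc2ccccc2)=CC#C1 | intermediate
13 | 3-(benzyloxy)-5,7,7-trimethoxybicyclo[4.2.0]octa-1,3,5-triene (dimethyl acetal) | COc1cc(OCc2ccccc2)cc2c1C(OC)(OC)C2 | intermediate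
14 | 3-(benzyloxy)-5-methoxybicyclo[4.2.0]octa-1,3,5-trien-7-one | COc1cc(OCc2ccccc2)cc2c1C(=O)C2 | intermediate
15 | bis[3-lithio-6-methoxy-2,4-bis(methoxymethoxy)phenyl]methane (lithium on each ring at the carbon between the two MOM ethers) | [Li]c1c(OCOC)cc(OC)c(Cc2c(OC)cc(OCOC)c([Li])c2OCOC)c1OCOC | intermediate
16 | dilithium bis-alkoxide in which each formerly lithiated carbon of the core is bonded to C7 of a 3-(benzyloxy)-5-methoxybicyclo[4.2.0]octa-1,3,5-trien-7-olate (mixture of diastereomers at the two C7 centres, configuration not defined) | COc1cc(OCOC)c(C2(O[Li])Cc3cc(OCc4ccccc4)cc(OC)c32)c(OCOC)c1Cc1c(OC)cc(OCOC)c(C2(O[Li])Cc3cc(OCc4ccccc4)cc(OC)c32)c1OCOC | intermediate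
17 | dilithium bis(ortho-quinodimethane enolate): each ring B opened to a 6-methylidenecyclohexa-2,4-dienylidene carrying the lithium enolate carbon bound to ring A (enolate geometry not specified) | COc1cc(OCOC)c(C(O[Li])=C2C(=C)C=C(OCc3ccccc3)C=C2OC)c(OCOC)c1Cc1c(OC)cc(OCOC)c(C(O[Li])=C2C(=C)C=C(OCc3ccccc3)C=C2OC)c1OCOC | intermediate
18 | tetra-MOM dibenzyl digriseophene A: methylenebis[6-methoxy-2,4-bis(methoxymethoxy)-3,1-phenylene] bis[4-(benzyloxy)-2-methoxy-6-methylphenyl ketone] | COc1cc(OCOC)c(C(=O)c2c(C)cc(OCc3ccccc3)cc2OC)c(OCOC)c1Cc1c(OC)cc(OCOC)c(C(=O)c2c(C)cc(OCc3ccccc3)cc2OC)c1OCOC | intermediate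
19 | tetra-MOM digriseophene A (the C4 phenol of each ring B free, four MOM ethers on rings A) | COc1cc(OCOC)c(C(=O)c2c(C)cc(O)cc2OC)c(OCOC)c1Cc1c(OC)cc(OCOC)c(C(=O)c2c(C)cc(O)cc2OC)c1OCOC | intermediate
20 | digriseophene A: methylenebis(2,4-dihydroxy-6-methoxy-3,1-phenylene) bis(4-hydroxy-2-methoxy-6-methylphenyl ketone), no stereocentres | COc1cc(O)c(C(=O)c2c(C)cc(O)cc2OC)c(O)c1Cc1c(OC)cc(O)c(C(=O)c2c(C)cc(O)cc2OC)c1O | target

Total step count: 8 steps.
Longest linear sequence: 6 steps (steps 1, 2, 3, 4, 7, 8); the benzocyclobutenone branch (steps 5, 6) joins at step 7.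

Steps most likely to fail

Step 7. The twofold metalation may stop short, the hindered aryllithium may add slowly and leave mono-adducts, and the ring-opened dienolate may be consumed by unreacted ketone or the alkoxide may fragment at the aryl–carbinol bond. The fallback sets out from 8 and returns at 18, replacing strain-release acylation by addition to an aldehyde and oxidation. Purchased 2,4-dihydroxy-6-methylbenzaldehyde F1 would be benzylated at the non-chelated 4-hydroxyl (BnBr, K2CO3, acetone) to 4-(benzyloxy)-2-hydroxy-6-methylbenzaldehyde F2 and methylated (MeI, K2CO3, DMF) to 4-(benzyloxy)-2-methoxy-6-methylbenzaldehyde F3. The dilithio species 15 generated from 8 would add to two equivalents of F3 to give the bis(diarylmethanol) F4 as a diastereomer mixture. Oxidation of both carbinols with Dess–Martin periodinane (NaHCO3, CH2Cl2) would then give 18.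

Step 2. Condensation may run past the dimer, because each ring of 5 keeps one nucleophilic carbon, giving trimers and higher oligomers. The fallback sets out from 2 and returns at 5, using bromine as a temporary blocking group. Monobromination of 2 (NBS, 1 equiv, MeCN, 0 °C) should give methyl 3-bromo-2,6-dihydroxy-4-methoxybenzoate F5, which has one free ring carbon only. Formaldehyde in aqueous KOH can then stop only at dimethyl 3,3'-methylenebis(5-bromo-2,6-dihydroxy-4-methoxybenzoate) F6. Hydrogenolysis of both C–Br bonds (H2, Pd/C, Et3N, MeOH) returns 5.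

Step 3. Hydrolysis of the hindered, doubly hydrogen-bonded esters may be incomplete, and the electron-rich polyphenol may suffer oxidative or retro-condensation breakdown in hot alkali. The fallback sets out from 5 and returns at 8, bypassing 7 by protecting before the carboxyl groups are removed. Alkylation of 5 (NaH, MOMCl, DMF, 0 °C to rt) should give dimethyl 3,3'-methylenebis[4-methoxy-2,6-bis(methoxymethoxy)benzoate] F7. Saponification (KOH, aq. DMSO, 90 °C; careful acidification) gives 3,3'-methylenebis[4-methoxy-2,6-bis(methoxymethoxy)benzoic acid] F8. Silver-catalysed protodecarboxylation of the ortho-alkoxy acids (Ag2CO3 10 mol%, AcOH 5 mol%, DMSO, 120 °C) then gives 8.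

Further compounds
F1 | step 7 | 2,4-dihydroxy-6-methylbenzaldehyde (purchased) | Cc1cc(O)cc(O)c1C=O
F2 | step 7 | 4-(benzyloxy)-2-hydroxy-6-methylbenzaldehyde | Cc1cc(OCc2ccccc2)cc(O)c1C=O
F3 | step 7 | 4-(benzyloxy)-2-methoxy-6-methylbenzaldehyde | COc1cc(OCc2ccccc2)cc(C)c1C=O
F4 | step 7 | bis(diarylmethanol) from 15 and two F3, carbinol carbons on both rings A between the MOM ethers (mixture of diastereomers, configuration not defined) | COc1cc(OCOC)c(C(O)c2c(C)cc(OCc3ccccc3)cc2OC)c(OCOC)c1Cc1c(OC)cc(OCOC)c(C(O)c2c(C)cc(OCc3ccccc3)cc2OC)c1OCOC
F5 | step 2 | methyl 3-bromo-2,6-dihydroxy-4-methoxybenzoate | COC(=O)c1c(O)cc(OC)c(Br)c1O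
F6 | step 2 | dimethyl 3,3'-methylenebis(5-bromo-2,6-dihydroxy-4-methoxybenzoate) | COC(=O)c1c(O)c(Br)c(OC)c(Cc2c(OC)c(Br)c(O)c(C(=O)OC)c2O)c1O
F7 | step 3 | dimethyl 3,3'-methylenebis[4-methoxy-2,6-bis(methoxymethoxy)benzoate] | COC(=O)c1c(OCOC)cc(OC)c(Cc2c(OC)cc(OCOC)c(C(=O)OC)c2OCOC)c1OCOC
F8 | step 3 | 3,3'-methylenebis[4-methoxy-2,6-bis(methoxymethoxy)benzoic acid] | OC(=O)c1c(OCOC)cc(OC)c(Cc2c(OC)cc(OCOC)c(C(=O)O)c2OCOC)c1OCOC
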